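## Retrosynthetic overview

1. **Feature.** C8–C8'' is the only bond not already present in two commercial flavones. It joins two ring A carbons, each lying between O7 and the pyrone oxygen O1 (on C8a) and para to O5. The halves differ only at the remote ring B oxygen: 4'-OMe in unit 1, 4'''-OH in unit 2.
2. **Last disconnection.** O7 and O7'' both stand ortho to that bond. The target is therefore traced back, by acetal cleavage and debenzylation, to a 7,7''-O-methylene-bridged biflavone (a dibenzo[d,f][1,3]dioxepine) with O5, O5'' and O4''' as benzyl ethers.
3. **Key disconnection.** C8–C8'' is cut to the open bis(flavon-7-yloxy)methane. In the forward sense this is a dehydrogenative aryl–aryl coupling with a trivalent-iodine oxidant, and both carbons carry only hydrogen.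
4. **Acetal disconnection.** The unsymmetrical acetal comes from acacetin 7-O-chloromethyl ether and the 7-OH of apigenin. The chloromethyl ether is made through the methylthiomethyl ether, because with a dihalomethane the first-formed halomethyl ether would outrun the dihalide for phenoxide and give the symmetrical acetal.
5. **Ring order.** All six rings of the target are bought with acacetin and apigenin. The only ring built is the temporary seven-membered dioxepine (step 5), which is opened again in step 7.

Key step: step 5

Assumption: the SMILES gives no descriptor for the hindered C8–C8'' axis, so the compound is prepared as the racemate.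

Locants: plain and single-primed numbers refer to unit 1 (acacetin half); double- and triple-primed numbers refer to unit 2 (apigenin half).

## Route

Step 1
Reactants: 1 acacetin (5,7-dihydroxy-2-(4-methoxyphenyl)chromen-4-one)
Product: 2 7-O-(methylthiomethyl)acacetin (5-hydroxy-2-(4-methoxyphenyl)-7-[(methylsulfanyl)methoxy]chromen-4-one)
Conditions: MeSCH2Cl (1.2 equiv), K2CO3 (1.5 equiv), NaI (0.1 equiv), DMF, 0 °C → rt
Reagents that add atoms: chloromethyl methyl sulfide, CSCCl
Why: Williamson ether synthesis in which carbonate ionises only the acidic 7-OH (a vinylogous acid through C4=O), while the 5-OH stays locked in its hydrogen bond to C4=O and is not alkylated.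

Step 2
Reactants: 2 7-O-(methylthiomethyl)acacetin
Product: 3 7-O-(chloromethyl)acacetin (7-(chloromethoxy)-5-hydroxy-2-(4-methoxyphenyl)chromen-4-one)
Conditions: SO2Cl2 (1.0 equiv), CH2Cl2, −20 → 0 °C, 30 min; volatiles removed in vacuo, residue used at once
Reagents that add atoms: sulfuryl chloride, O=S(=O)(Cl)Cl
Why: Chlorinolysis of an O,S-acetal, the standard conversion of aryl methylthiomethyl ethers into aryl chloromethyl ethers: sulfur is chlorinated much faster than ring A, the chlorosulfonium ion fragments to MeSCl and the aryloxymethyl cation, and chloride caps the cation.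

Step 3
Reactants: 3 7-O-(chloromethyl)acacetin; 4 apigenin (5,7-dihydroxy-2-(4-hydroxyphenyl)chromen-4-one)
Product: 5 (acacetin-7-yloxy)(apigenin-7-yloxy)methane, the unsymmetrical formaldehyde acetal with free 5-, 5''- and 4'''-OH
Conditions: 4 (1.5 equiv), K2CO3 (1.5 equiv), dry DMF, 0 °C → rt
Reagents that add atoms: none
Why: Williamson-type O-alkylation with an α-chloro ether: one equivalent of carbonate per apigenin ionises only the most acidic 7-OH (5-OH is chelated, 4'-OH is less acidic), and the excess of 4 keeps the product 4'''-OH protonated, so the mixed acetal should form without a second alkylation.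

Step 4
Reactants: 5 (acacetin-7-yloxy)(apigenin-7-yloxy)methane
Product: 6 7,7''-O-methylene-linked 5-O-benzylacacetin and 5,4'-di-O-benzylapigenin (open tribenzyl ether)
Conditions: BnBr (6 equiv), K2CO3 (8 equiv), nBu4NI (0.1 equiv), DMF, 70 °C
Reagents that add atoms: benzyl bromide, BrCc1ccccc1
Why: Exhaustive Williamson benzylation in which the 4'''-OH reacts first and the two chelated 5-OH groups follow on heating with excess reagent, while the base-stable diaryl acetal is untouched; etherifying O5 also moves the most nucleophilic ring A site from C6 to C8.

Step 5
Reactants: 6 open tribenzyl ether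
Product: 7 7,7''-O-methylene-bridged 8,8''-biflavone tribenzyl ether (racemic axis)
Conditions: PhI(OCOCF3)2 (1.2 equiv) premixed with BF3·OEt2 (2.4 equiv), CH2Cl2 (0.005 M in 6), −40 → −10 °C; aq NaHCO3
Reagents that add atoms: none
Why: PhI(OCOCF3)2 ionised by BF3 forms a charge-transfer complex with one trialkoxy ring A and removes one electron; C8 of the other ring A attacks C8 of this radical cation, and a second one-electron oxidation with loss of two protons rearomatises both rings, the iodane ending as PhI and two CF3CO2H. The closest known reaction is the trivalent-iodine (or MoCl5) mediated dehydrogenative coupling of two phenol-ether rings joined by a short O–X–O or carbon tether, a mild Scholl-type reaction established for dibenzo-fused seven- and eight-membered rings. The one ring closed is the seven-membered dibenzo[d,f][1,3]dioxepine C8–C7–O–CH2–O–C7''–C8'', by a formally 7-endo-trig attack in which both bond-forming atoms are the ring carbons ortho to the tether oxygens. No stereocentre is made; the new axis forms as a racemate and the bridge holds it at a small dihedral angle, which the small flanking atoms O1 and O1'' can accommodate. Cross-selectivity comes from the tether (no homodimer can arise and high dilution suppresses intermolecular coupling), and site chemoselectivity comes from ring A being the only arene with three oxygen donors, whereas each ring B carries one alkoxy group conjugated to the enone and the benzyl rings carry none. C8 must win over C6 in both halves: with O5 etherified, 5,7-dioxygenated flavones react with electrophiles at C8, which is para to O5 and flanked only by the endocyclic O1, while C6 is wedged between two acyclic alkoxy groups.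

Step 6
Reactants: 7 bridged biflavone tribenzyl ether
Product: 8 7,7''-O-methylene-4'-O-methylcupressuflavone (bridged biflavone with free 5-, 5''- and 4'''-OH)
Conditions: H2 (1 atm), 10% Pd/C, THF–MeOH, rt
Reagents that add atoms: none
Why: Catalytic hydrogenolysis of aryl benzyl ethers, under which the flavone C2=C3 bonds, the methyl ether, the non-benzylic O–CH2–O acetal and the biaryl bond should persist.

Step 7
Reactants: 8 7,7''-O-methylene-4'-O-methylcupressuflavone
Product: 9 4'-O-methylcupressuflavone (8,8''-biapigenin 4'-methyl ether, target, racemic axis)
Conditions: BCl3 (1 M in CH2Cl2, 10 equiv), CH2Cl2, −20 °C → rt; then cold dilute 1 M aq HCl–THF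
Reagents that add atoms: none
Why: Lewis-acid cleavage of an aryl methylene acetal with BCl3, the known way to open methylenedioxyarenes beside methoxy groups: chloride opens an O–CH2 bond of the boron-bound acetal, helped by relief of torsional strain in the bridged tetra-ortho-substituted biaryl, the aqueous quench releases the one-carbon unit as formaldehyde into the water layer, and the unchelated 4'-OMe is not attacked at or below room temperature.

## Compound list

| No. | Name | SMILES | Role |
|---|---|---|---|
| 1 | acacetin | COc1ccc(cc1)-c1cc(=O)c2c(O)cc(O)cc2o1 | starting material |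
| 2 | 7-O-(methylthiomethyl)acacetin | COc1ccc(cc1)-c1cc(=O)c2c(O)cc(OCSC)cc2o1 | intermediate |
| 3 | 7-O-(chloromethyl)acacetin | COc1ccc(cc1)-c1cc(=O)c2c(O)cc(OCCl)cc2o1 | intermediate |
| 4 | apigenin | O=c1cc(-c2ccc(O)cc2)oc2cc(O)cc(O)c12 | starting material |
| 5 | (acacetin-7-yloxy)(apigenin-7-yloxy)methane | COc1ccc(cc1)-c1cc(=O)c2c(O)cc(OCOc3cc(O)c4c(=O)cc(-c5ccc(O)cc5)oc4c3)cc2o1 | intermediate |
| 6 | 7,7''-O-methylene-linked 5-O-benzylacacetin and 5,4'-di-O-benzylapigenin | COc1ccc(cc1)-c1cc(=O)c2c(OCc3ccccc3)cc(OCOc3cc(OCc4ccccc4)c4c(=O)cc(-c5ccc(OCc6ccccc6)cc5)oc4c3)cc2o1 | intermediate |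
| 7 | 7,7''-O-methylene-bridged 8,8''-biflavone tribenzyl ether | COc1ccc(cc1)-c1cc(=O)c2c(OCc3ccccc3)cc3OCOc4cc(OCc5ccccc5)c5c(=O)cc(-c6ccc(OCc7ccccc7)cc6)oc5c4-c3c2o1 | intermediate |
| 8 | 7,7''-O-methylene-4'-O-methylcupressuflavone | COc1ccc(cc1)-c1cc(=O)c2c(O)cc3OCOc4cc(O)c5c(=O)cc(-c6ccc(O)cc6)oc5c4-c3c2o1 | intermediate |
| 9 | 4'-O-methylcupressuflavone | COc1ccc(-c2cc(=O)c3c(O)cc(O)c(-c4c(O)cc(O)c5c(=O)cc(-c6ccc(O)cc6)oc45)c3o2)cc1 | target |

Total step count: 7
Longest linear sequence: 7 steps (from acacetin; apigenin enters unmodified in step 3)

## Steps most likely to fail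

**1. Step 5.**
- The basic pyrone carbonyls may bind BF3 and turn ring A into a flavylium-like arene that is no longer oxidised.
- The meta-trioxygenated ring may capture the iodane at C8 as a diaryliodonium salt instead of forming the C–C bond.
- Bond formation may drift to C6.
- The peri 5-O-benzyl groups may be lost before coupling.

Fallback (both carbons prefunctionalised, reductive coupling): from 6, NIS (2.2 equiv) with catalytic CF3CO2H in MeCN–CH2Cl2 should iodinate C8 and C8'', the usual site for 5,7-di-O-alkylflavones, to give the tethered 8,8''-diiodide F1. Activated Cu powder (zerovalent copper) in DMF at 120 °C then closes the same dioxepine by an intramolecular Ullmann coupling, the classical entry to 8,8''-biflavone ethers. The route is rejoined at 7.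

**2. Step 3.**
- Alkylation may compete at the 4'-oxygen of apigenin.
- A second alkylation may occur.
- Traces of water may hydrolyse the chloromethyl ether.

Fallback (only one free hydroxyl offered): from 4, Ac2O–pyridine gives apigenin triacetate F2. PhSH–imidazole in NMP removes only the 7-acetate, whose phenoxide is the best leaving group, to give 5,4'-di-O-acetylapigenin F3. The single free 7-OH of F3 is alkylated with 3 (K2CO3, 1 equiv, DMF, 0 °C → rt) to give the diacetate of the mixed acetal F4. Methanolysis (catalytic K2CO3, MeOH–THF) removes both acetates and the route is rejoined at 5.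

**3. Step 7.**
- The acetal oxygens are vinylogous ester oxygens and become still poorer donors once boron chelates O5 and C4=O, so ring opening may stall.
- The boron chelates may precipitate.
- Forcing conditions may start demethylation at O4'.
- The released one-carbon electrophile may attack C6.

Fallback (hard acid with a soft nucleophile instead of chloride opening and hydrolysis): from 8, BF3·OEt2 with 1,3-propanedithiol in CH2Cl2 at rt lets sulfur attack the activated CH2 directly. The methylene carbon is trapped irreversibly as a cyclic dithioacetal and aryl methyl ethers are left alone. This leads straight to 9, and no new compound arises (F0).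

## Further compounds

F1 | step 5 | tethered 8,8''-diiodide of 6 | COc1ccc(cc1)-c1cc(=O)c2c(OCc3ccccc3)cc(OCOc3cc(OCc4ccccc4)c4c(=O)cc(-c5ccc(OCc6ccccc6)cc5)oc4c3I)c(I)c2o1
F2 | step 3 | apigenin triacetate | CC(=O)Oc1ccc(cc1)-c1cc(=O)c2c(OC(C)=O)cc(OC(C)=O)cc2o1
F3 | step 3 | 5,4'-di-O-acetylapigenin | CC(=O)Oc1ccc(cc1)-c1cc(=O)c2c(OC(C)=O)cc(O)cc2o1
F4 | step 3 | 5'',4'''-diacetate of the mixed acetal 5 | COc1ccc(cc1)-c1cc(=O)c2c(O)cc(OCOc3cc(OC(C)=O)c4c(=O)cc(-c5ccc(OC(C)=O)cc5)oc4c3)cc2o1
F0 | step 7 | none | none
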